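**Plan**
1. Retrosynthetic cuts, in order: ring B (the 2-aryloxyresorcinol ring) is taken back by one H2 to a 2-aryloxycyclohexane-1,3-dione. Next the ether bond between the ring A oxygen and C2 of ring B is cut. Then ring B itself (enone + malonate), the enone C=C (cross metathesis) and the ring A–CH2 bond (B-alkyl Suzuki coupling).
2. Enabling feature: C2 of ring B lies between the two oxygen-bearing carbons C1 and C3, so ring B is a masked cyclohexane-1,3-dione. At that oxidation level C2 is the only acidic CH2. It accepts a diazo group and so changes from a nucleophilic into an electrophilic (carbenoid) carbon, which the electron-rich, doubly ortho-substituted arene never is.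
3. Ring A is a 5-alkylresorcinol with two equivalent OH groups. It enters the ring closure unprotected, and either OH gives the same product.
4. Forward order: the C14 diene is joined to ring A, the enone is made, ring B is built as the dione, and the diazo group is transferred. The 20-membered ring is closed by rhodium-carbenoid O–H insertion, and ring B is aromatised last.
5. Stereochemistry: the target has no stereocentre. The transient centre at C5 of the ring B precursor is racemic and is erased on aromatisation.

Key step: step 6

Assumptions: 1,3-bis(benzyloxy)-5-bromobenzene is taken as a catalogue compound; the racemic or tautomerising intermediates of steps 3, 6 and 7 lose their stereocentres later, so their SMILES carry no configuration.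

Step 1
Reactants: 1 tetradeca-1,13-diene; 2 9-borabicyclo[3.3.1]nonane (9-BBN); 3 1,3-bis(benzyloxy)-5-bromobenzene
Product: 5 1,3-bis(benzyloxy)-5-(tetradec-13-en-1-yl)benzene, via 9-(tetradec-13-en-1-yl)-9-BBN 4 (not isolated)
Conditions: 1 (3 equiv), 2 (1 equiv), THF, 0 °C to rt; then 3, PdCl2(dppf) (3 mol %), 3 M aq NaOH, THF, 65 °C
Reagents that add atoms: none
Why: Anti-Markovnikov hydroboration of one vinyl group (the excess of diene keeps double hydroboration low) followed by B-alkyl Suzuki–Miyaura coupling should join the sp3 chain end to the aryl bromide and leave the second vinyl group untouched.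

Step 2
Reactants: 5 1,3-bis(benzyloxy)-5-(tetradec-13-en-1-yl)benzene; 6 but-3-en-2-one (methyl vinyl ketone)
Product: 7 (E)-16-[3,5-bis(benzyloxy)phenyl]hexadec-3-en-2-one
Conditions: 6 (3 equiv), second-generation Hoveyda–Grubbs catalyst (2 mol %), CH2Cl2, 40 °C
Reagents that add atoms: none
Why: Olefin cross metathesis between a readily homodimerising terminal alkene and an electron-poor enone that does not homodimerise is selective for the cross product and should give the E enone under thermodynamic control.

Step 3
Reactants: 7 (E)-16-[3,5-bis(benzyloxy)phenyl]hexadec-3-en-2-one; 8 dimethyl malonate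
Product: 11 5-{12-[3,5-bis(benzyloxy)phenyl]dodecyl}cyclohexane-1,3-dione, via keto ester 9 (not isolated), via keto acid 10 (not isolated)
Conditions: NaOMe (1.2 equiv), MeOH–THF, reflux; then 2 M aq NaOH, reflux; then 6 M HCl to pH 1, reflux
Reagents that add atoms: none
Why: Michael addition of the malonate anion to the enone, Claisen (Dieckmann-type) closure of the methyl ketone enolate onto one ester, saponification and decarboxylation of the β-keto acid form the classical route to 5-alkylcyclohexane-1,3-diones, and the stereocentres of 9 and 10 vanish in the achiral 11.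

Step 4
Reactants: 11 5-{12-[3,5-bis(benzyloxy)phenyl]dodecyl}cyclohexane-1,3-dione
Product: 12 5-[12-(3,5-dihydroxyphenyl)dodecyl]cyclohexane-1,3-dione
Conditions: H2 (1 atm), 10% Pd/C, EtOAc–EtOH, rt
Reagents that add atoms: none
Why: Hydrogenolysis of benzyl aryl ethers over palladium is fast at 1 atm and room temperature, conditions under which the enolised 1,3-dione should not be reduced.

Step 5
Reactants: 12 5-[12-(3,5-dihydroxyphenyl)dodecyl]cyclohexane-1,3-dione
Product: 13 2-diazo-5-[12-(3,5-dihydroxyphenyl)dodecyl]cyclohexane-1,3-dione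
Conditions: p-ABSA (1.05 equiv), Et3N (1.1 equiv), MeCN, 0 °C to rt
Reagents that add atoms: 4-acetamidobenzenesulfonyl azide (p-ABSA), CC(=O)Nc1ccc(cc1)S(=O)(=O)N=[N+]=[N-]
Why: In this Regitz diazo transfer Et3N deprotonates only the 1,3-dione (pKa about 5, against about 9 for the resorcinol OH groups), and the C2 enolate carbon attacks the terminal nitrogen of the sulfonyl azide, so N2 is delivered to C2 alone.

Step 6
Reactants: 13 2-diazo-5-[12-(3,5-dihydroxyphenyl)dodecyl]cyclohexane-1,3-dione
Product: 15 macrocyclic 2-aryloxy-3-hydroxycyclohex-2-en-1-one (dihydro form of the target), via rhodium carbenoid 14 (not isolated)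
Conditions: Rh2(OAc)4 (2 mol %), 4 Å molecular sieves, ClCH2CH2Cl, 80 °C, argon; 13 added by syringe pump over 12 h, final concentration 1 mM
Reagents that add atoms: none
Why: Rh2(OAc)4 expels N2 from the diazo carbon C2 and leaves a strongly electrophilic rhodium carbenoid 14 flanked by two carbonyl groups; a phenolic oxygen of ring A adds to this carbon to give a rhodium-associated oxonium ylide, and proton transfer followed by enolisation gives 15. The closest known reaction type is the rhodium-carbenoid O–H insertion of 2-diazo-1,3-dicarbonyl compounds into phenols and alcohols, which is also known in its intramolecular form for cyclic ethers up to macrocyclic size. The 20-membered ring (the ether O, three carbons of ring A, twelve CH2 and four carbons of ring B) closes end to end, formally 20-exo because the breaking C=Rh bond lies outside the new ring, and slow addition keeps the stationary concentration of 13 so low that the unimolecular closure should win over chain growth. No lasting stereocentre is made: C2 becomes sp2 on enolisation, and C5 is stereogenic only through the rapidly exchanging keto and enol positions, is racemic and is flattened in step 7. Site selectivity is built into the substrate, since the diazo group can sit only on C2 and the two OH groups of ring A are interchanged by the local mirror plane of that ring, so that both give the same 15. Chemoselectivity for O–H over C–H rests on the much faster ylide and proton-transfer path of acceptor-substituted carbenoids with phenols, on the absence of any hydrogen next to the carbenoid carbon (no 1,2-shift) and on the strained bicyclo[2.2.1]heptane that a transannular C–H insertion would require.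

Step 7
Reactants: 15 macrocyclic 2-aryloxy-3-hydroxycyclohex-2-en-1-one
Product: 17 tris-TBS ether of the target, via tris-TBS cyclohexadiene 16 (not isolated)
Conditions: TBSOTf (4 equiv), Et3N (6 equiv), CH2Cl2, 0 °C to rt; pentane, filtration, evaporation; then DDQ (1.1 equiv), 2,4,6-collidine (2 equiv), toluene, 0 °C to rt
Reagents that add atoms: tert-butyldimethylsilyl triflate (TBSOTf), CC(C)(C)[Si](C)(C)OS(=O)(=O)C(F)(F)F
Why: Soft enolisation should turn the vinylogous acid into a 1,3-bis(silyloxy)cyclohexa-1,3-diene and cap the phenol, after which hydride abstraction by DDQ and proton loss (the DDQ dehydrogenation of silyl enol ethers) aromatise ring B, erase the C5 centre and leave the electron-rich product shielded by its silyl groups.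

Step 8
Reactants: 17 tris-TBS ether of the target
Product: 18 target macrocycle CNP0314249.0
Conditions: KHF2 (6 equiv), MeOH–THF, rt, argon
Reagents that add atoms: none
Why: Fluoride cleavage of aryl silyl ethers with the weakly acidic KHF2 should free the three phenols without passing through air-sensitive phenoxides.

**Compound list**
1 | tetradeca-1,13-diene | C=CCCCCCCCCCCCC=C | starting material
2 | 9-borabicyclo[3.3.1]nonane (9-BBN, drawn as the monomer) | B1C2CCCC1CCC2 | starting material
3 | 1,3-bis(benzyloxy)-5-bromobenzene | Brc1cc(OCc2ccccc2)cc(OCc2ccccc2)c1 | starting material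
4 | 9-(tetradec-13-en-1-yl)-9-borabicyclo[3.3.1]nonane | C=CCCCCCCCCCCCCB1C2CCCC1CCC2 | intermediate
5 | 1,3-bis(benzyloxy)-5-(tetradec-13-en-1-yl)benzene | C=CCCCCCCCCCCCCc1cc(OCc2ccccc2)cc(OCc2ccccc2)c1 | intermediate
6 | but-3-en-2-one (methyl vinyl ketone) | CC(=O)C=C | starting material
7 | (E)-16-[3,5-bis(benzyloxy)phenyl]hexadec-3-en-2-one | CC(=O)/C=C/CCCCCCCCCCCCc1cc(OCc2ccccc2)cc(OCc2ccccc2)c1 | intermediate
8 | dimethyl malonate | COC(=O)CC(=O)OC | starting material
9 | methyl 6-{12-[3,5-bis(benzyloxy)phenyl]dodecyl}-2,4-dioxocyclohexane-1-carboxylate (racemic, C1 epimerisable) | COC(=O)C1C(CCCCCCCCCCCCc2cc(OCc3ccccc3)cc(OCc3ccccc3)c2)CC(=O)CC1=O | intermediate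
10 | 6-{12-[3,5-bis(benzyloxy)phenyl]dodecyl}-2,4-dioxocyclohexane-1-carboxylic acid (racemic, C1 epimerisable) | OC(=O)C1C(CCCCCCCCCCCCc2cc(OCc3ccccc3)cc(OCc3ccccc3)c2)CC(=O)CC1=O | intermediate
11 | 5-{12-[3,5-bis(benzyloxy)phenyl]dodecyl}cyclohexane-1,3-dione | O=C1CC(CCCCCCCCCCCCc2cc(OCc3ccccc3)cc(OCc3ccccc3)c2)CC(=O)C1 | intermediate
12 | 5-[12-(3,5-dihydroxyphenyl)dodecyl]cyclohexane-1,3-dione | O=C1CC(CCCCCCCCCCCCc2cc(O)cc(O)c2)CC(=O)C1 | intermediate
13 | 2-diazo-5-[12-(3,5-dihydroxyphenyl)dodecyl]cyclohexane-1,3-dione | O=C1CC(CCCCCCCCCCCCc2cc(O)cc(O)c2)CC(=O)C1=[N+]=[N-] | intermediate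
14 | rhodium carbenoid at C2 of the dione ring (drawn as the free carbene; in the flask C2 is bound to Rh2(OAc)4) | O=C1CC(CCCCCCCCCCCCc2cc(O)cc(O)c2)CC(=O)[C]1 | intermediate
15 | 20-membered macrocycle: 3-hydroxycyclohex-2-en-1-one whose C2 carries the oxygen of a 3-oxy-5-hydroxyphenyl ring A and whose C5 is tied by (CH2)12 to the remaining meta carbon of ring A (racemic, enol tautomer) | Oc1cc2cc(c1)OC1=C(O)CC(CC1=O)CCCCCCCCCCCC2 | intermediate
16 | tris-TBS derivative of 15: ring B as 1,3-bis(silyloxy)-2-aryloxycyclohexa-1,3-diene, ring A phenol as silyl ether (racemic) | CC(C)(C)[Si](C)(C)Oc1cc2cc(c1)OC1=C(O[Si](C)(C)C(C)(C)C)CC(C=C1O[Si](C)(C)C(C)(C)C)CCCCCCCCCCCC2 | intermediate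
17 | tris(tert-butyldimethylsilyl) ether of the target | CC(C)(C)[Si](C)(C)Oc1cc2cc(c1)Oc1c(O[Si](C)(C)C(C)(C)C)cc(cc1O[Si](C)(C)C(C)(C)C)CCCCCCCCCCCC2 | intermediate
18 | CNP0314249.0: macrocyclic diaryl ether, ring A 3-oxy-5-hydroxyphenyl, ring B 2,6-dihydroxyphenyl bound to the ether O at C1 and to the (CH2)12 chain at C4 | Oc1cc2cc(c1)Oc1c(O)cc(cc1O)CCCCCCCCCCCC2 | target

**Step count and risks**
Total step count: 8. Longest linear sequence: 8 steps (from 1 to 18).

**Steps most likely to fail**

Step 6.
- What may go wrong: chain growth by intermolecular O–H insertion, or attack of the carbenoid on the electron-rich ring carbons of ring A, overtakes the ring closure.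
- Change of approach: the same ether bond is made between two separate molecules at ordinary concentration. The macrocycle is then closed at the ring A–CH2 bond by an intramolecular B-alkyl Suzuki–Miyaura coupling.
- The fallback sets out from 1. Cross metathesis of an excess of 1 with 6 should give (E)-hexadeca-3,15-dien-2-one F1.
- Treatment with 8 under the conditions of step 3 leads through the keto ester F2 and the keto acid F3 to 5-(dodec-11-en-1-yl)cyclohexane-1,3-dione F4.
- Diazo transfer as in step 5 gives the 2-diazo dione F5.
- Rh2(OAc)4 and an excess of purchased 5-bromoresorcinol (Oc1cc(O)cc(Br)c1) give 2-(3-bromo-5-hydroxyphenoxy)-5-(dodec-11-en-1-yl)-3-hydroxycyclohex-2-en-1-one F6.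
- Silylation and DDQ as in step 7 lead through the tris-TBS cyclohexadiene F7 to the tris-TBS bromo diaryl ether F8.
- 2 adds to the vinyl group to give the B-alkyl borane F9. This is closed with PdCl2(dppf) and K3PO4 in THF–DMF under high dilution to 17, where the route is rejoined.

Step 7.
- What may go wrong: the second enol silylation next to the bulky aryloxy group stalls, or DDQ goes on to oxidise the benzylic positions of the electron-rich product.
- Change of approach: oxidant-free catalytic dehydrogenation.
- The fallback sets out from 15, which is heated with 10% Pd/C in triglyme at about 200 °C under an argon stream. H2 is lost; this is the known conversion of cyclohexane-1,3-diones into resorcinols.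
- It comes back to the route at 18, so steps 7 and 8 both drop out. No new compound is made (entry F0).

Step 5.
- What may go wrong: electrophilic attack of the sulfonyl azide or of the diazo product on the unprotected resorcinol ring (azo coupling) competes with transfer to C2.
- Change of approach: ring A is masked during the diazo transfer.
- The fallback sets out from 12. TBSCl and imidazole in DMF give the tris-silyl compound F10 (two aryl silyl ethers and one silyl enol ether).
- Aqueous acetic acid in THF cleaves only the labile vinylogous silyl ester and gives the bis(aryl TBS ether) dione F11.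
- Diazo transfer as in step 5 gives the protected diazo dione F12.
- Et3N·3HF in THF removes the two aryl silyl groups without touching the diazo dione, and the route is rejoined at 13.

**Further compounds**
F1 | step 6 | (E)-hexadeca-3,15-dien-2-one | CC(=O)/C=C/CCCCCCCCCCC=C
F2 | step 6 | methyl 6-(dodec-11-en-1-yl)-2,4-dioxocyclohexane-1-carboxylate (racemic) | COC(=O)C1C(CCCCCCCCCCC=C)CC(=O)CC1=O
F3 | step 6 | 6-(dodec-11-en-1-yl)-2,4-dioxocyclohexane-1-carboxylic acid (racemic) | OC(=O)C1C(CCCCCCCCCCC=C)CC(=O)CC1=O
F4 | step 6 | 5-(dodec-11-en-1-yl)cyclohexane-1,3-dione | O=C1CC(CCCCCCCCCCC=C)CC(=O)C1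
F5 | step 6 | 2-diazo-5-(dodec-11-en-1-yl)cyclohexane-1,3-dione | O=C1CC(CCCCCCCCCCC=C)CC(=O)C1=[N+]=[N-]
F6 | step 6 | 2-(3-bromo-5-hydroxyphenoxy)-5-(dodec-11-en-1-yl)-3-hydroxycyclohex-2-en-1-one (racemic) | Oc1cc(Br)cc(c1)OC1=C(O)CC(CC1=O)CCCCCCCCCCC=C
F7 | step 6 | tris-TBS cyclohexadiene derived from F6 (racemic) | CC(C)(C)[Si](C)(C)Oc1cc(Br)cc(c1)OC1=C(O[Si](C)(C)C(C)(C)C)CC(C=C1O[Si](C)(C)C(C)(C)C)CCCCCCCCCCC=C
F8 | step 6 | tris-TBS bromo diaryl ether with dodec-11-enyl chain | CC(C)(C)[Si](C)(C)Oc1cc(Br)cc(c1)Oc1c(O[Si](C)(C)C(C)(C)C)cc(cc1O[Si](C)(C)C(C)(C)C)CCCCCCCCCCC=C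
F9 | step 6 | 9-BBN adduct of F8 | CC(C)(C)[Si](C)(C)Oc1cc(Br)cc(c1)Oc1c(O[Si](C)(C)C(C)(C)C)cc(cc1O[Si](C)(C)C(C)(C)C)CCCCCCCCCCCCB1C2CCCC1CCC2
F0 | step 7 | none | none
F10 | step 5 | tris-silyl derivative of 12 (two aryl TBS ethers, one TBS enol ether; racemic) | CC(C)(C)[Si](C)(C)Oc1cc(O[Si](C)(C)C(C)(C)C)cc(CCCCCCCCCCCCC2CC(=O)C=C(O[Si](C)(C)C(C)(C)C)C2)c1
F11 | step 5 | 5-{12-[3,5-bis(tert-butyldimethylsilyloxy)phenyl]dodecyl}cyclohexane-1,3-dione | CC(C)(C)[Si](C)(C)Oc1cc(O[Si](C)(C)C(C)(C)C)cc(CCCCCCCCCCCCC2CC(=O)CC(=O)C2)c1
F12 | step 5 | 2-diazo-5-{12-[3,5-bis(tert-butyldimethylsilyloxy)phenyl]dodecyl}cyclohexane-1,3-dione | CC(C)(C)[Si](C)(C)Oc1cc(O[Si](C)(C)C(C)(C)C)cc(CCCCCCCCCCCCC2CC(=O)C(=[N+]=[N-])C(=O)C2)c1
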